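1. Whatever happens in these closed flasks, the starting complex charged stays counted: as itself, as complex with one or two exchanged, or as self-condensation product.

| flask | starting complex | incoming ligand | remark | time |
|---|---|---|---|---|
| Friday's | 0.28 M | 0.21 M | run made earlier |  |
| Tuesday's | 0.44 M | 0.21 M | run made earlier |  |
| flask | 0.20 M | 0.210 M |  | 3.0 h |

- Friday's (time / min: complex with one exchanged / %, starting complex / %): 1.00: 32, 28; 5.00: 40, 4; 25.0: 38, 1; 120: 32, 3
- Tuesday's (time / min: complex with one exchanged / %, starting complex / %): 1.00: 27, 22; 5.00: 32, 3; 25.0: 32, 3; 120: 21, 0

(readings scatter by 2 percentage points)

- a species is counted by the starting complex in it: one self-condensation product counts as two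
- what was read earlier has a scatter of 2 percentage points, one standard deviation
- reactions considered so far: starting complex + incoming ligand <-> leaving ligand + complex with one exchanged; complex with one exchanged + incoming ligand <-> leaving ligand + complex with two exchanged; 2 starting complex -> self-condensation product

* time up to 3.0 h at which complex with one exchanged stands highest
* the amount of complex with one exchanged, in percent of the starting complex charged, at that time

2. One thing looks wrong. In Friday's run the incoming ligand covers 75.0 % of the starting complex charged, and at 5.00 min the starting complex reads 4 %, yet complex with one exchanged reads 40 %.

3. Forward exchange goes with starting complex times incoming ligand, but self-condensation goes with the square of starting complex, so the split between them goes with incoming ligand over starting complex.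

4. At that reading time, the share of spent starting complex read as complex with one exchanged is 41.7 % in Friday's run and 33.0 % in Tuesday's.

5. I write share = ligand / (ligand + w × starting complex), with both as charged. Friday's run gives w = 1.05 and Tuesday's 0.969. Their mean, 1.01, is my condensation weight, a selectivity factor read from the runs. It also takes in whatever went on to complex with two exchanged.

6. For the flask, I reckon a peak of 51.0 %.

7. The forecast gives 52 % (44 % to 60 %) at 0.15 h (0.07 h to 0.5 h). Its grounds: “Leaving ligand therefore regenerates starting complex, which drains slowly into self-condensation product.”

8. The flask peaks at 48.8 % at 0.0537 h.

    starting complex + incoming ligand ⇌ leaving ligand + complex with one exchanged (K = 51.0, k = 5.60 M⁻¹ min⁻¹)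
    complex with one exchanged + incoming ligand ⇌ leaving ligand + complex with two exchanged (K = 1.50, k = 0.860 M⁻¹ min⁻¹)
    2 starting complex → self-condensation product (k = 2.50 M⁻¹ min⁻¹)

9. By that peak, starting complex has fallen to 7.36 %, with self-condensation product at 33.8 % and complex with two exchanged at 10.0 %. Later, with starting complex at 1.73 % by 3.00 h, complex with one exchanged stands at 35.4 % and self-condensation product at 42.6 %. My weight lands 2.2 percentage points high; the forecast's time is 2.79 times the flask's. With 0.36 M of incoming ligand, the weight gives 64.1 %; that flask gives 56.9 %.

(The numbers in the tables are simulated on assumed constants; scatter was added.)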